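Remarks on the chemistry. Labdane numbering is used for both halves: C1–C2 is the acetic arm on C10, C3–C4 the isobutyric unit on C5, ring B is C5–C10, ring C is O–C8–C9–C11–C12–C13, C17 is the methyl on C8 and C20 the methyl on C10; primed locants belong to the diol half. Assumption: the configuration is taken exactly as drawn in the SMILES, that is 5S,8S,9R,10R in both bicycles, 13R in the vinyl half, 13′S,14′R in the diol half.

## Analysis of the target

The target is an ester-linked dimer of two 2,3-seco-labdane units. Each unit is a cis-fused 2-oxabicyclo[4.4.0]decane: ring B (C5–C10) is carbocyclic and ring C (O, C8, C9, C11, C12, C13) is a tetrahydropyran whose two ether carbons are fully substituted. Each bicycle has five stereocentres (C5, C8, C9, C10, C13) and the same ring configuration. One face of ring B carries the C20 methyl, 9-H, the C17 methyl and the isobutyric unit on C5; the other carries the C1 acetic arm, C11 and the ring oxygen. The halves differ only in the side chain: the vinyl half is 13R, and the diol half is 13′S with a 14′R carbinol and the C15′ oxygen esterified by C2 of the vinyl half. Sensitive features are the tertiary allylic ether at C13 of the vinyl half (ionises in strong acid), the vinyl group (no hydrogenolysis), the single ester link (no hydrolytic unmasking at the end) and three carboxyl groups of very different hindrance. The synthesis is hard because C10 is quaternary and flanked by tertiary C5 (which bears quaternary C4) and tertiary C9. It is also hard because 9-H is cis to the C20 methyl, which rules out degradation of common labdanes, and because two stereochemically different chains sit on identical cores. The strategy rests on the C9–C10 bond of ring B: C11 is cis to the acetic arm C1 and 9-H is cis to the C20 methyl, which is exactly the arrangement of the four substituents of an E-trisubstituted alkene C9=C10.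

## Retrosynthetic reasoning

Target 50 is taken back to its triallyl ester 49. The three carboxyl groups are unmasked last because the only other ester, the C2–O–C15′ link, must survive. Allyl esters leave by palladium-catalysed allyl transfer, which touches neither that link, nor the vinyl group, nor the acid-labile allylic ether at C13.

Compound 49 is cut at the ester bond C2(=O)–O15′ into acid 48 (vinyl half) and diol 26 (diol half). This is the one bond that joins two fragments of equal size, so the cut gives the greatest convergence. The forward acylation should be regioselective on its own, since the C15′ hydroxyl is primary and the C14′ hydroxyl is secondary and neopentylic. Acid 48 comes from diallyl ester 47, because the CH2-bound C2 ester saponifies while the α,α-dimethyl C3 ester does not.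

The vinyl group of 47 is traced through thiocarbonate 46 to the 14,15-diol of 45. Both halves then descend from the same kind of intermediate, the diacid diols 44 and 25, which differ only at C13 and C14. One sequence run twice serves both halves, and no alkene or allylic ether is present while acid is in use. Esters 45 and 26 arise from 44 and 25 by O-alkylation of the carboxylates.

In 25 (and 44) the C8–O bond of ring C is cut, which leads to alkene 24 (43) with the C13 oxygen still masked. The cut is made at C8 and not at C13 because C13 is a stereocentre that can be bought from 6, whereas C8 can be set by the ring system itself. The forward step has to protonate C7, close the six-membered ether on the face of the C9 chain, and in the same operation remove the tert-butyl, acetonide and silyl groups.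

Alkene 24 goes back through enol triflate 23 to ketone 22, so the C7 oxygen left by the cycloaddition is used to place the double bond and is then removed. In 22 the C4–C5 bond is cut: the isobutyrate unit arrives as ketene acetal 5 (from 4) by conjugate addition to enone 20. This bond is made late, on the ring, because the ring then dictates the face of attack at C5. Removing the C17 methyl from 20 gives 19; the forward alkylation is unambiguous because C8 is the only enolisable position of that enone.

The C20 methyl of 19 is traced through tosylhydrazone 18 to the formyl group of 17. The formyl group is what activates the dienophile, and it has to be gone before enolate and silyl ketene acetal chemistry begins.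

Enone 17 is cut at C8–C9 and C5–C10 into E-enal 14 and diene 15. Both cuts are taken together because they sit on one face of the C9=C10 alkene of 14. A suprafacial cycloaddition then turns alkene geometry into the C9/C10 relation and closes ring B, with the quaternary centre formed in the same step. The forward reaction has to choose the C=C bond over the formyl group, and one enantiotopic face, independently of the remote chain stereocentres.

Enal 14 comes from allylic alcohol 13 and diester 12. The trisubstituted alkene of 12 is cut into aldehyde 11 and phosphonate 3 (from 1 and 2). The unequal ester groups of 3 are chosen so that only the conjugated ester is reduced and the acetic arm keeps its carboxyl oxidation level.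

Aldehyde 11 is traced through 10, 9 and 8 to epoxide 7 and to 6. C14 comes from the asymmetric epoxidation and C13 from opening of the epoxide with inversion. The vinyl half needs the mirror-image chain, so the same five operations with the antipodal ligand give 27 to 31. Compounds 32 to 43 then repeat 12 to 24.

## Alternatives that were turned down

Alternative 1: Ring A is kept as a sacrificial carbocycle. The C2–O and O–C3 bonds of the seven-membered anhydride A1 are traced to the C2–C3 bond of the tricyclic 2,3-diketone A2. In the forward key step a peracid inserts oxygen between the two carbonyl groups (Baeyer–Villiger oxidation of an α-diketone) and expands ring A to A1.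
- For it: inside a decalin the C5/C10 relation and the congested C4–C5–C10 array exist from the start and never have to be made by an intermolecular addition at C5. A1 would be opened by the C15′ hydroxyl of 26 at the less hindered C2 carbonyl, which forms the ester link and leaves the C3 acid free with no protecting group. On end-game economy this is stronger than the chosen route, which spends allylation, selective saponification and deallylation.
- Against it: A2 requires a tricyclic 8,13-epoxylabdane with 9-H cis to the C20 methyl and a cis B/C fusion. Sclareol-type feedstocks have the other C9 configuration, so rings A and B would have to be built anew or C9 inverted next to a quaternary centre. The peracid must also spare the vinyl group, and the diol half still needs a separate way to its free acids.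
- Comparison: the chosen strategy gives up the protecting-group-free union. In return it sets C9 and C10 in one step from alkene geometry and never builds a ring only to cleave it.

Alternative 2: A cation–olefin cyclisation of a nerol-derived chain. The C9–C10 and C8–O bonds of the cis-fused lactone aldehyde A3 are cut, which leads to the acyclic Z-olefin enal ester A4. In the forward key step EtAlCl2 activates the enal, the Z-trisubstituted alkene attacks C10 through C9 to close ring B, and the tert-butyl ester oxygen captures the C8 cation to close the lactone.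
- For it: one operation forms ring B and the C8–O bond and sets C8, C9 and C10. A3 is common to both halves because C13 is still a carbonyl carbon, so one ring-forming sequence serves where the chosen route runs two in parallel. On convergence it is clearly stronger.
- Against it: C5 must be set enantioselectively in the open chain, beside quaternary C4, and must then steer the folding. The 9-H/C20 relation depends on chair versus boat folding and on which face of the enal is attacked, not on a stereospecific rule. Both C13 configurations must then be made from a lactone carbonyl by two successive carbon additions, so a tertiary ether stereocentre is created twice, once in each sense, under weak control.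
- Comparison: the chosen route takes C13 and C14 from an asymmetric epoxidation and fixes C9/C10 by suprafacial cycloaddition, at the price of duplicated steps.

Alternative 3: A Wolff rearrangement that builds C1 and the ester link together. The C1–C10 and C2–O15′ bonds are cut, leading to the C10 diazoketone A6 and the diol 26. In the forward key step AgO2CPh or light converts A6 into ketene A7 by a 1,2-shift of C10 with retention, and the primary C15′ hydroxyl adds to give A5, which is the same compound as 49.
- For it: the inter-half ester forms without a free C2 acid, a coupling agent or a selective saponification, and the hindered neopentylic C1–C10 bond is made intramolecularly. On the union itself it is at least as good as the carbodiimide coupling used here.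
- Against it: the step closes no ring and sets no stereocentre, so the whole bicyclic core must still come from another method. C10 must first carry a carboxyl group that is turned into an acid chloride and a diazoketone at a fully substituted carbon. The carbene or ketene must ignore four alkenes (vinyl and allyl groups) and the free C14′ hydroxyl.
- Comparison: the chosen strategy places its risk in a step that builds ring B and two stereocentres and keeps the union as a routine esterification.

Key step: step 11

## Steps

Step 1
Reactants: 1 trimethyl phosphonoacetate; 2 tert-butyl bromoacetate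
Product: 3 4-tert-butyl 1-methyl 2-(dimethoxyphosphoryl)butanedioate (racemic)
Conditions: NaH, THF, 0 to 23 °C
Reagents that add atoms: none
Why: C-alkylation of the stabilised phosphonate anion by a reactive α-bromo ester; the two unequal ester groups later allow the conjugated ester alone to be reduced.

Step 2
Reactants: 4 tert-butyl isobutyrate
Product: 5 (1-tert-butoxy-2-methylprop-1-enyloxy)trimethylsilane
Conditions: LiN(i-Pr)2, THF, −78 °C; Me3SiCl, −78 to 23 °C
Reagents that add atoms: chlorotrimethylsilane, C[Si](C)(C)Cl
Why: O-silylation of the lithium ester enolate; the enolate carbon bears two methyl groups, so no geometric isomers arise.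

Step 3
Reactants: 6 geraniol
Product: 7 (2R,3R)-2,3-epoxygeraniol
Conditions: Ti(Oi-Pr)4 (5 mol%), D-(−)-diethyl tartrate (6 mol%), t-BuOOH, 4 Å molecular sieves, CH2Cl2, −20 °C
Reagents that add atoms: tert-butyl hydroperoxide, CC(C)(C)OO
Why: Sharpless asymmetric epoxidation of the allylic alcohol; the D-tartrate complex should deliver oxygen to the face that gives the (2R,3R) epoxide, which fixes C14′ and, after step 4, C13′; the remote 6,7-alkene is not an allylic alcohol and stays.

Step 4
Reactants: 7 (2R,3R)-2,3-epoxygeraniol
Product: 8 (2R,3S)-3,7-dimethyloct-6-ene-1,2,3-triol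
Conditions: HClO4 (5 mol%), THF/H2O 3:1, 0 °C
Reagents that add atoms: water, O
Why: Acid-catalysed epoxide hydrolysis; water should attack the tertiary carbon, which best carries positive charge, from the rear, so C3 is inverted and C2 retained.

Step 5
Reactants: 8 (2R,3S)-3,7-dimethyloct-6-ene-1,2,3-triol
Product: 9 (2S)-2-[(4R)-2,2-dimethyl-1,3-dioxolan-4-yl]-6-methylhept-5-en-2-ol
Conditions: 2-methoxypropene, pyridinium p-toluenesulfonate (cat.), CH2Cl2, 0 °C
Reagents that add atoms: 2-methoxypropene, COC(C)=C
Why: Kinetic acetonide formation should engage the primary hydroxyl and its secondary neighbour; the tertiary hydroxyl reacts slowest and stays free.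

Step 6
Reactants: 9 (2S)-2-[(4R)-2,2-dimethyl-1,3-dioxolan-4-yl]-6-methylhept-5-en-2-ol
Product: 10 triethylsilyl ether of 9
Conditions: Et3SiOTf, 2,6-lutidine, CH2Cl2, −78 to 0 °C
Reagents that add atoms: triethylsilyl trifluoromethanesulfonate, CC[Si](CC)(CC)OS(=O)(=O)C(F)(F)F
Why: A silyl triflate silylates the hindered tertiary alcohol; this masks the oxygen that later closes ring C and prevents lactol formation after step 7.

Step 7
Reactants: 10 triethylsilyl ether of 9
Product: 11 (4S)-4-[(4R)-2,2-dimethyl-1,3-dioxolan-4-yl]-4-(triethylsilyloxy)pentanal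
Conditions: O3, CH2Cl2/MeOH, −78 °C; Me2S, −78 to 23 °C
Reagents that add atoms: ozone, [O-][O+]=O
Why: Ozonolysis of the only alkene with reductive work-up; acetal and silyl ether are inert.

Step 8
Reactants: 11 (4S)-4-[(4R)-2,2-dimethyl-1,3-dioxolan-4-yl]-4-(triethylsilyloxy)pentanal; 3 4-tert-butyl 1-methyl 2-(dimethoxyphosphoryl)butanedioate
Product: 12 4-tert-butyl 1-methyl (2E)-2-[(4S)-4-[(4R)-2,2-dimethyl-1,3-dioxolan-4-yl]-4-(triethylsilyloxy)pentylidene]butanedioate
Conditions: NaH, THF, 0 to 23 °C
Reagents that add atoms: none
Why: Horner–Wadsworth–Emmons olefination; the stabilised phosphonate should place the chain trans to the conjugated ester (E), the geometry later read out as the C9/C10 relation; a minor Z isomer would be removed by chromatography.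

Step 9
Reactants: 12 4-tert-butyl 1-methyl (2E)-alkylidenebutanedioate of the diol-half chain
Product: 13 tert-butyl (3E,7S)-7-[(4R)-2,2-dimethyl-1,3-dioxolan-4-yl]-3-(hydroxymethyl)-7-(triethylsilyloxy)oct-3-enoate
Conditions: i-Bu2AlH (2.2 equiv), CH2Cl2, −78 °C
Reagents that add atoms: none
Why: Hydride reduction of the methyl ester to the allylic alcohol; the tert-butyl ester is too hindered to react at −78 °C and also resists lactonisation by the new hydroxyl.

Step 10
Reactants: 13 tert-butyl (3E,7S)-3-(hydroxymethyl)oct-3-enoate of the diol-half chain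
Product: 14 tert-butyl (3E,7S)-7-[(4R)-2,2-dimethyl-1,3-dioxolan-4-yl]-3-formyl-7-(triethylsilyloxy)oct-3-enoate
Conditions: Dess–Martin periodinane, NaHCO3, CH2Cl2, 0 to 23 °C
Reagents that add atoms: none
Why: Buffered Dess–Martin oxidation of the allylic alcohol; neutral conditions keep the E geometry and stop the alkene moving into conjugation with the ester.

Step 11
Reactants: 14 tert-butyl (3E,7S)-7-[(4R)-2,2-dimethyl-1,3-dioxolan-4-yl]-3-formyl-7-(triethylsilyloxy)oct-3-enoate; 15 (E)-1-methoxy-3-(trimethylsilyloxy)buta-1,3-diene
Product: 17 (9S,10R) ring B enone aldehyde of the diol-half series, via cycloadduct 16 (not isolated)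
Conditions: (R)-3,3-diphenyl-1-(o-tolyl)tetrahydro-1H,3H-pyrrolo[1,2-c][1,3,2]oxazaborole (20 mol%, from (R)-α,α-diphenylprolinol and tri-o-tolylboroxine), HNTf2 (18 mol%), 15 (2.5 equiv), CH2Cl2, −78 to −40 °C; then CF3CO2H (cat.), CH2Cl2, 0 °C
Reagents that add atoms: none
Why: The protonated oxazaborolidine binds the formyl oxygen of 14 (the α-substituent enforces the s-trans enal and a formyl C–H···O contact to the ring oxygen) and lowers the LUMO of the C9=C10 bond; 15 then adds in a concerted, asynchronous [4+2] process, its unsubstituted terminus bonding to the β-carbon C9 and its methoxy-bearing terminus to the α-carbon C10, the normal polarity match. The closest known reaction type is the Lewis-acid-catalysed Diels–Alder reaction of 1-alkoxy-3-siloxybutadienes with α-substituted enals to 4-formyl-4-alkylcyclohexenones, together with oxazaborolidinium-catalysed additions of dienes to α,β-disubstituted enals. Ring B (C5–C10) closes as a six-membered carbocycle by forming C8–C9 and C5–C10 on one face of the alkene; acid then hydrolyses the silyl enol ether of 16 and eliminates the C5 methoxy group to give the C5=C6 enone. Because the addition is suprafacial, the E geometry of 14 alone places C11 cis to the acetic arm and the formyl group cis to 9-H, so the C9/C10 relation is substrate-controlled; the endo/exo question concerns only the methoxy carbon, which becomes sp2. The absolute configuration (9S,10R) has to come from the catalyst, since C13 and C14 are five and six bonds from the reacting alkene: an aryl group of the (R)-catalyst is expected to shield one face of the bound enal so that the diene enters on the other. Three selectivities are needed: attack at C=C rather than at the formyl carbon (secured by the binding mode, which activates the alkene, and by the low temperature), regiochemistry (secured by the two oxygen substituents of 15) and enantiofacial selectivity (secured by the catalyst).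

Step 12
Reactants: 17 (9S,10R) ring B enone aldehyde of the diol-half series
Product: 19 (9S,10S)-10-methyl ring B enone of the diol-half series, via tosylhydrazone 18 (not isolated)
Conditions: TsNHNH2 (1.05 equiv), THF, 23 °C, concentrate from toluene; catecholborane, CHCl3, 0 °C; NaOAc·3H2O, 65 °C
Reagents that add atoms: none
Why: Caglioti-type reduction in the Kabalka variant: the aldehyde condenses far faster than the conjugated ketone, catecholborane reduces the C=N bond, and acetate releases sulfinate and nitrogen to leave the C20 methyl; a cyclohexenone locked s-trans should be slow towards catecholborane.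

Step 13
Reactants: 19 (9S,10S)-10-methyl ring B enone of the diol-half series
Product: 20 (9S,10R)-8,10-dimethyl ring B enone of the diol-half series (C8 epimers)
Conditions: LiN(i-Pr)2 (1.05 equiv), THF, −78 °C; CH3I, DMPU, −78 to −40 °C
Reagents that add atoms: iodomethane, CI
Why: Kinetic α′-deprotonation and alkylation; C8 is the only enolisable ring position because C10 is quaternary, and the tert-butyl ester neither enolises competitively nor accepts the enolate; the C8 configuration is irrelevant because C8 becomes sp2 in step 15.

Step 14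
Reactants: 20 (9S,10R)-8,10-dimethyl ring B enone of the diol-half series; 5 (1-tert-butoxy-2-methylprop-1-enyloxy)trimethylsilane
Product: 22 (5S,9S,10S) C7 ketone bearing the tert-butyl isobutyrate unit on C5 (C8 epimers), via silyl enol ether 21 (not isolated)
Conditions: 5 (2 equiv), HNTf2 (5 mol%), CH2Cl2, −78 to −40 °C; then K2CO3, MeOH, 0 °C
Reagents that add atoms: none
Why: Mukaiyama–Michael addition catalysed by the silyl triflimide formed in situ; its early transition state tolerates the congested C4–C5–C10 array. The new C5 stereocentre should form by axial attack on the half-chair that has the C1 arm axial and the C9 chain equatorial, anti to both, so C4 ends cis to the C20 methyl; methanolysis of the silyl enol ether gives the ketone.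

Step 15
Reactants: 22 (5S,9S,10S) C7 ketone of the diol-half series
Product: 23 (5S,9R,10S) C7=C8 enol triflate of the diol-half series
Conditions: Tf2O, 2,6-di-tert-butyl-4-methylpyridine, CH2Cl2, 0 to 23 °C
Reagents that add atoms: trifluoromethanesulfonic anhydride, O=S(=O)(OS(=O)(=O)C(F)(F)F)C(F)(F)F
Why: Enol triflate formation through the O-triflyloxycarbenium ion, which should lose the C8 proton to give the more substituted, tetrasubstituted alkene; the axial C9 chain removes allylic 1,2-strain from that isomer.

Step 16
Reactants: 23 (5S,9R,10S) C7=C8 enol triflate of the diol-half series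
Product: 24 (5S,9S,10S) C7=C8 alkene of the diol-half series
Conditions: Pd(OAc)2 (5 mol%), PPh3 (10 mol%), n-Bu3N, HCO2H, DMF, 60 °C
Reagents that add atoms: none
Why: Palladium-catalysed formate reduction of a vinyl triflate (oxidative addition, formate exchange, loss of CO2, reductive elimination); the alkene stays where the triflate was, leaving C8 as the carbon that forms the tertiary cation.

Step 17
Reactants: 24 (5S,9S,10S) C7=C8 alkene of the diol-half series
Product: 25 (5S,8S,9R,10R,13S,14R) diol diacid of the diol half
Conditions: CF3CO2H/CH2Cl2 1:1, 0 to 23 °C; then H2O, 23 °C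
Reagents that add atoms: none
Why: Acid-mediated Markovnikov hydroalkoxylation: protonation at C7 gives the tertiary C8 cation, which the C13 oxygen captures as a six-membered ether, while the same acid removes the silyl, acetonide and tert-butyl groups. C8 is set because only the cis-fused ring (oxygen on the face of the axial C9 chain, C17 methyl axial) keeps the bulky C5 substituent equatorial, and the closure is reversible, so this isomer should be both the kinetic and the thermodynamic product; C13 does not ionise because it bears an oxygenated neighbour.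

Step 18
Reactants: 25 (5S,8S,9R,10R,13S,14R) diol diacid of the diol half
Product: 26 diallyl ester of 25
Conditions: CH2=CHCH2Br, Cs2CO3, DMF, 0 to 23 °C
Reagents that add atoms: allyl bromide, C=CCBr
Why: O-alkylation of caesium carboxylates; SN2 attack on allyl bromide is indifferent to the hindrance of the C3′ carboxyl, and the hydroxyl groups are not alkylated under these conditions.

Step 19
Reactants: 6 geraniol
Product: 27 (2S,3S)-2,3-epoxygeraniol
Conditions: Ti(Oi-Pr)4 (5 mol%), L-(+)-diethyl tartrate (6 mol%), t-BuOOH, 4 Å molecular sieves, CH2Cl2, −20 °C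
Reagents that add atoms: tert-butyl hydroperoxide, CC(C)(C)OO
Why: Sharpless asymmetric epoxidation as in step 3 with the antipodal ligand, which should give the mirror-image epoxide needed for the 13R chain of the vinyl half.

Step 20
Reactants: 27 (2S,3S)-2,3-epoxygeraniol
Product: 28 (2S,3R)-3,7-dimethyloct-6-ene-1,2,3-triol
Conditions: HClO4 (5 mol%), THF/H2O 3:1, 0 °C
Reagents that add atoms: water, O
Why: Acid-catalysed epoxide hydrolysis at the tertiary carbon with inversion, as in step 4.

Step 21
Reactants: 28 (2S,3R)-3,7-dimethyloct-6-ene-1,2,3-triol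
Product: 29 (2R)-2-[(4S)-2,2-dimethyl-1,3-dioxolan-4-yl]-6-methylhept-5-en-2-ol
Conditions: 2-methoxypropene, pyridinium p-toluenesulfonate (cat.), CH2Cl2, 0 °C
Reagents that add atoms: 2-methoxypropene, COC(C)=C
Why: Kinetic acetonide formation on the primary/secondary diol, as in step 5.

Step 22
Reactants: 29 (2R)-2-[(4S)-2,2-dimethyl-1,3-dioxolan-4-yl]-6-methylhept-5-en-2-ol
Product: 30 triethylsilyl ether of 29
Conditions: Et3SiOTf, 2,6-lutidine, CH2Cl2, −78 to 0 °C
Reagents that add atoms: triethylsilyl trifluoromethanesulfonate, CC[Si](CC)(CC)OS(=O)(=O)C(F)(F)F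
Why: Silylation of the tertiary alcohol with a silyl triflate, as in step 6.

Step 23
Reactants: 30 triethylsilyl ether of 29
Product: 31 (4R)-4-[(4S)-2,2-dimethyl-1,3-dioxolan-4-yl]-4-(triethylsilyloxy)pentanal
Conditions: O3, CH2Cl2/MeOH, −78 °C; Me2S, −78 to 23 °C
Reagents that add atoms: ozone, [O-][O+]=O
Why: Ozonolysis with reductive work-up, as in step 7.

Step 24
Reactants: 31 (4R)-4-[(4S)-2,2-dimethyl-1,3-dioxolan-4-yl]-4-(triethylsilyloxy)pentanal; 3 4-tert-butyl 1-methyl 2-(dimethoxyphosphoryl)butanedioate
Product: 32 4-tert-butyl 1-methyl (2E)-2-[(4R)-4-[(4S)-2,2-dimethyl-1,3-dioxolan-4-yl]-4-(triethylsilyloxy)pentylidene]butanedioate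
Conditions: NaH, THF, 0 to 23 °C
Reagents that add atoms: none
Why: E-selective Horner–Wadsworth–Emmons olefination, as in step 8.

Step 25
Reactants: 32 4-tert-butyl 1-methyl (2E)-alkylidenebutanedioate of the vinyl-half chain
Product: 33 tert-butyl (3E,7R)-7-[(4S)-2,2-dimethyl-1,3-dioxolan-4-yl]-3-(hydroxymethyl)-7-(triethylsilyloxy)oct-3-enoate
Conditions: i-Bu2AlH (2.2 equiv), CH2Cl2, −78 °C
Reagents that add atoms: none
Why: Selective hydride reduction of the methyl ester beside the hindered tert-butyl ester, as in step 9.

Step 26
Reactants: 33 tert-butyl (3E,7R)-3-(hydroxymethyl)oct-3-enoate of the vinyl-half chain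
Product: 34 tert-butyl (3E,7R)-7-[(4S)-2,2-dimethyl-1,3-dioxolan-4-yl]-3-formyl-7-(triethylsilyloxy)oct-3-enoate
Conditions: Dess–Martin periodinane, NaHCO3, CH2Cl2, 0 to 23 °C
Reagents that add atoms: none
Why: Buffered Dess–Martin oxidation of the allylic alcohol, as in step 10.

Step 27
Reactants: 34 tert-butyl (3E,7R)-7-[(4S)-2,2-dimethyl-1,3-dioxolan-4-yl]-3-formyl-7-(triethylsilyloxy)oct-3-enoate; 15 (E)-1-methoxy-3-(trimethylsilyloxy)buta-1,3-diene
Product: 36 (9S,10R) ring B enone aldehyde of the vinyl-half series, via cycloadduct 35 (not isolated)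
Conditions: (R)-3,3-diphenyl-1-(o-tolyl)tetrahydro-1H,3H-pyrrolo[1,2-c][1,3,2]oxazaborole (20 mol%), HNTf2 (18 mol%), 15 (2.5 equiv), CH2Cl2, −78 to −40 °C; then CF3CO2H (cat.), CH2Cl2, 0 °C
Reagents that add atoms: none
Why: The same catalytic Diels–Alder reaction as step 11; the same catalyst enantiomer should give the same ring configuration because the inverted chain centres are too remote to influence the face of attack.

Step 28
Reactants: 36 (9S,10R) ring B enone aldehyde of the vinyl-half series
Product: 38 (9S,10S)-10-methyl ring B enone of the vinyl-half series, via tosylhydrazone 37 (not isolated)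
Conditions: TsNHNH2 (1.05 equiv), THF, 23 °C, concentrate from toluene; catecholborane, CHCl3, 0 °C; NaOAc·3H2O, 65 °C
Reagents that add atoms: none
Why: Caglioti-type reduction of the aldehyde tosylhydrazone to the C20 methyl, as in step 12.

Step 29
Reactants: 38 (9S,10S)-10-methyl ring B enone of the vinyl-half series
Product: 39 (9S,10R)-8,10-dimethyl ring B enone of the vinyl-half series (C8 epimers)
Conditions: LiN(i-Pr)2 (1.05 equiv), THF, −78 °C; CH3I, DMPU, −78 to −40 °C
Reagents that add atoms: iodomethane, CI
Why: Alkylation of the only available ketone enolate (C8), as in step 13.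

Step 30
Reactants: 39 (9S,10R)-8,10-dimethyl ring B enone of the vinyl-half series; 5 (1-tert-butoxy-2-methylprop-1-enyloxy)trimethylsilane
Product: 41 (5S,9S,10S) C7 ketone bearing the tert-butyl isobutyrate unit on C5 (vinyl-half series, C8 epimers), via silyl enol ether 40 (not isolated)
Conditions: 5 (2 equiv), HNTf2 (5 mol%), CH2Cl2, −78 to −40 °C; then K2CO3, MeOH, 0 °C
Reagents that add atoms: none
Why: Mukaiyama–Michael addition anti to the C1 arm and the C9 chain, as in step 14; C5 is set by the ring, not by the chain.

Step 31
Reactants: 41 (5S,9S,10S) C7 ketone of the vinyl-half series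
Product: 42 (5S,9R,10S) C7=C8 enol triflate of the vinyl-half series
Conditions: Tf2O, 2,6-di-tert-butyl-4-methylpyridine, CH2Cl2, 0 to 23 °C
Reagents that add atoms: trifluoromethanesulfonic anhydride, O=S(=O)(OS(=O)(=O)C(F)(F)F)C(F)(F)F
Why: Formation of the more substituted enol triflate, as in step 15.

Step 32
Reactants: 42 (5S,9R,10S) C7=C8 enol triflate of the vinyl-half series
Product: 43 (5S,9S,10S) C7=C8 alkene of the vinyl-half series
Conditions: Pd(OAc)2 (5 mol%), PPh3 (10 mol%), n-Bu3N, HCO2H, DMF, 60 °C
Reagents that add atoms: none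
Why: Palladium-catalysed formate reduction of the vinyl triflate, as in step 16.

Step 33
Reactants: 43 (5S,9S,10S) C7=C8 alkene of the vinyl-half series
Product: 44 (5S,8S,9R,10R,13R,14S) diol diacid of the vinyl-half series
Conditions: CF3CO2H/CH2Cl2 1:1, 0 to 23 °C; then H2O, 23 °C
Reagents that add atoms: none
Why: Acid-mediated ring C closure with concurrent loss of the silyl, acetonide and tert-butyl groups, as in step 17; C8 is set by the ring B chair, so it comes out the same although C13 is inverted, and no vinyl group is yet present to suffer from the acid.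

Step 34
Reactants: 44 (5S,8S,9R,10R,13R,14S) diol diacid of the vinyl-half series
Product: 45 diallyl ester of 44
Conditions: CH2=CHCH2Br, Cs2CO3, DMF, 0 to 23 °C
Reagents that add atoms: allyl bromide, C=CCBr
Why: O-alkylation of both caesium carboxylates, as in step 18; it masks the acids before thiocarbonate formation.

Step 35
Reactants: 45 diallyl ester of 44
Product: 46 cyclic 14,15-thiocarbonate of 45
Conditions: 1,1′-thiocarbonyldiimidazole, DMAP (cat.), toluene, 80 °C
Reagents that add atoms: 1,1′-thiocarbonyldiimidazole, S=C(n1ccnc1)n1ccnc1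
Why: First stage of the Corey–Winter olefination; the 1,2-diol closes a five-membered thiocarbonate.

Step 36
Reactants: 46 cyclic 14,15-thiocarbonate of 45
Product: 47 (5S,8S,9R,10R,13R) vinyl diallyl ester
Conditions: 1,3-dimethyl-2-phenyl-1,3,2-diazaphospholidine, THF, 40 °C
Reagents that add atoms: none
Why: Corey–Winter elimination in the Corey–Hopkins variant: the phosphorus reagent removes sulfur and the carbene-like intermediate loses CO2 to give the terminal alkene under neutral conditions; C13 is untouched and stays R.

Step 37
Reactants: 47 (5S,8S,9R,10R,13R) vinyl diallyl ester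
Product: 48 C2 acid of the vinyl half (C3 allyl ester retained)
Conditions: LiOH·H2O, THF/H2O 3:1, 0 to 23 °C; then 1 M HCl to pH 4, 0 °C
Reagents that add atoms: lithium hydroxide, [Li+].[OH-]
Why: Site-selective saponification; hydroxide reaches the CH2-bound C2 ester but not the α,α-dimethyl C3 ester buried between C5 and C10.

Step 38
Reactants: 48 C2 acid of the vinyl half; 26 diallyl ester of 25
Product: 49 triallyl ester of the target
Conditions: EDC·HCl, DMAP, CH2Cl2, 0 to 23 °C
Reagents that add atoms: none
Why: Steglich esterification; the primary C15′ hydroxyl of 26 should be acylated in preference to the secondary C14′ hydroxyl, which is neopentylic and less nucleophilic.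

Step 39
Reactants: 49 triallyl ester of the target
Product: 50 CNP0271961.3
Conditions: Pd(PPh3)4 (5 mol%), morpholine, THF, 23 °C
Reagents that add atoms: none
Why: Palladium-catalysed allyl transfer to morpholine (Tsuji–Trost deallylation) frees all three acids through π-allyl complexes without nucleophilic attack at any carbonyl, so the C2–O–C15′ ester, the vinyl group and the C13 allylic ether remain.

## Compound list

1 | trimethyl phosphonoacetate | COC(=O)CP(=O)(OC)OC | starting material
2 | tert-butyl bromoacetate | BrCC(=O)OC(C)(C)C | starting material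
3 | 4-tert-butyl 1-methyl 2-(dimethoxyphosphoryl)butanedioate (racemic) | COC(=O)C(CC(=O)OC(C)(C)C)P(=O)(OC)OC | intermediate
4 | tert-butyl isobutyrate | CC(C)C(=O)OC(C)(C)C | starting material
5 | (1-tert-butoxy-2-methylprop-1-enyloxy)trimethylsilane | CC(C)=C(OC(C)(C)C)O[Si](C)(C)C | intermediate
6 | geraniol | CC(C)=CCC/C(C)=C/CO | starting material
7 | (2R,3R)-2,3-epoxygeraniol | CC(C)=CCC[C@@]1(C)O[C@@H]1CO | intermediate
8 | (2R,3S)-3,7-dimethyloct-6-ene-1,2,3-triol | CC(C)=CCC[C@](C)(O)[C@H](O)CO | intermediate
9 | (2S)-2-[(4R)-2,2-dimethyl-1,3-dioxolan-4-yl]-6-methylhept-5-en-2-ol | CC(C)=CCC[C@](C)(O)[C@H]1COC(C)(C)O1 | intermediate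
10 | triethylsilyl ether of 9 | CC(C)=CCC[C@](C)(O[Si](CC)(CC)CC)[C@H]1COC(C)(C)O1 | intermediate
11 | (4S)-4-[(4R)-2,2-dimethyl-1,3-dioxolan-4-yl]-4-(triethylsilyloxy)pentanal | O=CCC[C@](C)(O[Si](CC)(CC)CC)[C@H]1COC(C)(C)O1 | intermediate
12 | 4-tert-butyl 1-methyl (2E)-2-[(4S)-4-[(4R)-2,2-dimethyl-1,3-dioxolan-4-yl]-4-(triethylsilyloxy)pentylidene]butanedioate | COC(=O)/C(CC(=O)OC(C)(C)C)=C/CC[C@](C)(O[Si](CC)(CC)CC)[C@H]1COC(C)(C)O1 | intermediate
13 | tert-butyl (3E,7S)-7-[(4R)-2,2-dimethyl-1,3-dioxolan-4-yl]-3-(hydroxymethyl)-7-(triethylsilyloxy)oct-3-enoate | OC/C(CC(=O)OC(C)(C)C)=C/CC[C@](C)(O[Si](CC)(CC)CC)[C@H]1COC(C)(C)O1 | intermediate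
14 | tert-butyl (3E,7S)-7-[(4R)-2,2-dimethyl-1,3-dioxolan-4-yl]-3-formyl-7-(triethylsilyloxy)oct-3-enoate (E-enal, diol-half chain) | O=C/C(CC(=O)OC(C)(C)C)=C/CC[C@](C)(O[Si](CC)(CC)CC)[C@H]1COC(C)(C)O1 | intermediate
15 | (E)-1-methoxy-3-(trimethylsilyloxy)buta-1,3-diene | CO/C=C/C(=C)O[Si](C)(C)C | starting material
16 | cycloadduct of 14 and 15 (5-methoxy, C6=C7 silyl enol ether, C9 and C10 as in 17, C5 epimers) | COC1C=C(O[Si](C)(C)C)C[C@H](CC[C@](C)(O[Si](CC)(CC)CC)[C@H]2COC(C)(C)O2)[C@]1(C=O)CC(=O)OC(C)(C)C | intermediate
17 | (9S,10R) ring B enone aldehyde, diol-half series (C7 ketone, C5=C6, formyl and CH2CO2t-Bu on C10, chain on C9) | O=C1C=C[C@@](C=O)(CC(=O)OC(C)(C)C)[C@@H](CC[C@](C)(O[Si](CC)(CC)CC)[C@H]2COC(C)(C)O2)C1 | intermediate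
18 | E-tosylhydrazone of 17 | Cc1ccc(cc1)S(=O)(=O)N/N=C/[C@@]2(CC(=O)OC(C)(C)C)C=CC(=O)C[C@@H]2CC[C@](C)(O[Si](CC)(CC)CC)[C@H]3COC(C)(C)O3 | intermediate
19 | (9S,10S)-10-methyl ring B enone, diol-half series | O=C1C=C[C@@](C)(CC(=O)OC(C)(C)C)[C@@H](CC[C@](C)(O[Si](CC)(CC)CC)[C@H]2COC(C)(C)O2)C1 | intermediate
20 | (9S,10R)-8,10-dimethyl ring B enone, diol-half series (C8 epimers) | CC1C(=O)C=C[C@@](C)(CC(=O)OC(C)(C)C)[C@H]1CC[C@](C)(O[Si](CC)(CC)CC)[C@H]2COC(C)(C)O2 | intermediate
21 | (5S,9S,10S) C6=C7 trimethylsilyl enol ether, diol-half series (C8 epimers) | CC1C(O[Si](C)(C)C)=C[C@H](C(C)(C)C(=O)OC(C)(C)C)[C@@](C)(CC(=O)OC(C)(C)C)[C@H]1CC[C@](C)(O[Si](CC)(CC)CC)[C@H]2COC(C)(C)O2 | intermediate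
22 | (5S,9S,10S) C7 ketone with the tert-butyl isobutyrate unit on C5 cis to the C20 methyl, diol-half series (C8 epimers) | CC1C(=O)C[C@H](C(C)(C)C(=O)OC(C)(C)C)[C@@](C)(CC(=O)OC(C)(C)C)[C@H]1CC[C@](C)(O[Si](CC)(CC)CC)[C@H]2COC(C)(C)O2 | intermediate
23 | (5S,9R,10S) C7=C8 enol triflate, diol-half series | CC1=C(OS(=O)(=O)C(F)(F)F)C[C@H](C(C)(C)C(=O)OC(C)(C)C)[C@@](C)(CC(=O)OC(C)(C)C)[C@H]1CC[C@](C)(O[Si](CC)(CC)CC)[C@H]2COC(C)(C)O2 | intermediate
24 | (5S,9S,10S) C7=C8 alkene, diol-half series | CC1=CC[C@H](C(C)(C)C(=O)OC(C)(C)C)[C@@](C)(CC(=O)OC(C)(C)C)[C@H]1CC[C@](C)(O[Si](CC)(CC)CC)[C@H]2COC(C)(C)O2 | intermediate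
25 | (5S,8S,9R,10R,13S,14R) diol diacid of the diol half (rings B and C closed, 14,15-diol, C2 and C3 acids) | OC[C@@H](O)[C@]1(C)CC[C@@H]2[C@](C)(CC(=O)O)[C@@H](C(C)(C)C(=O)O)CC[C@]2(C)O1 | intermediate
26 | diallyl ester of 25 | OC[C@@H](O)[C@]1(C)CC[C@@H]2[C@](C)(CC(=O)OCC=C)[C@@H](C(C)(C)C(=O)OCC=C)CC[C@]2(C)O1 | intermediate
27 | (2S,3S)-2,3-epoxygeraniol | CC(C)=CCC[C@]1(C)O[C@H]1CO | intermediate
28 | (2S,3R)-3,7-dimethyloct-6-ene-1,2,3-triol | CC(C)=CCC[C@@](C)(O)[C@@H](O)CO | intermediate
29 | (2R)-2-[(4S)-2,2-dimethyl-1,3-dioxolan-4-yl]-6-methylhept-5-en-2-ol | CC(C)=CCC[C@@](C)(O)[C@@H]1COC(C)(C)O1 | intermediate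
30 | triethylsilyl ether of 29 | CC(C)=CCC[C@@](C)(O[Si](CC)(CC)CC)[C@@H]1COC(C)(C)O1 | intermediate
31 | (4R)-4-[(4S)-2,2-dimethyl-1,3-dioxolan-4-yl]-4-(triethylsilyloxy)pentanal | O=CCC[C@@](C)(O[Si](CC)(CC)CC)[C@@H]1COC(C)(C)O1 | intermediate
32 | 4-tert-butyl 1-methyl (2E)-2-[(4R)-4-[(4S)-2,2-dimethyl-1,3-dioxolan-4-yl]-4-(triethylsilyloxy)pentylidene]butanedioate | COC(=O)/C(CC(=O)OC(C)(C)C)=C/CC[C@@](C)(O[Si](CC)(CC)CC)[C@@H]1COC(C)(C)O1 | intermediate
33 | tert-butyl (3E,7R)-7-[(4S)-2,2-dimethyl-1,3-dioxolan-4-yl]-3-(hydroxymethyl)-7-(triethylsilyloxy)oct-3-enoate | OC/C(CC(=O)OC(C)(C)C)=C/CC[C@@](C)(O[Si](CC)(CC)CC)[C@@H]1COC(C)(C)O1 | intermediate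
34 | tert-butyl (3E,7R)-7-[(4S)-2,2-dimethyl-1,3-dioxolan-4-yl]-3-formyl-7-(triethylsilyloxy)oct-3-enoate (E-enal, vinyl-half chain) | O=C/C(CC(=O)OC(C)(C)C)=C/CC[C@@](C)(O[Si](CC)(CC)CC)[C@@H]1COC(C)(C)O1 | intermediate
35 | cycloadduct of 34 and 15 (C9 and C10 as in 36, C5 epimers) | COC1C=C(O[Si](C)(C)C)C[C@H](CC[C@@](C)(O[Si](CC)(CC)CC)[C@@H]2COC(C)(C)O2)[C@]1(C=O)CC(=O)OC(C)(C)C | intermediate
36 | (9S,10R) ring B enone aldehyde, vinyl-half series | O=C1C=C[C@@](C=O)(CC(=O)OC(C)(C)C)[C@@H](CC[C@@](C)(O[Si](CC)(CC)CC)[C@@H]2COC(C)(C)O2)C1 | intermediate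
37 | E-tosylhydrazone of 36 | Cc1ccc(cc1)S(=O)(=O)N/N=C/[C@@]2(CC(=O)OC(C)(C)C)C=CC(=O)C[C@@H]2CC[C@@](C)(O[Si](CC)(CC)CC)[C@@H]3COC(C)(C)O3 | intermediate
38 | (9S,10S)-10-methyl ring B enone, vinyl-half series | O=C1C=C[C@@](C)(CC(=O)OC(C)(C)C)[C@@H](CC[C@@](C)(O[Si](CC)(CC)CC)[C@@H]2COC(C)(C)O2)C1 | intermediate
39 | (9S,10R)-8,10-dimethyl ring B enone, vinyl-half series (C8 epimers) | CC1C(=O)C=C[C@@](C)(CC(=O)OC(C)(C)C)[C@H]1CC[C@@](C)(O[Si](CC)(CC)CC)[C@@H]2COC(C)(C)O2 | intermediate
40 | (5S,9S,10S) C6=C7 trimethylsilyl enol ether, vinyl-half series (C8 epimers) | CC1C(O[Si](C)(C)C)=C[C@H](C(C)(C)C(=O)OC(C)(C)C)[C@@](C)(CC(=O)OC(C)(C)C)[C@H]1CC[C@@](C)(O[Si](CC)(CC)CC)[C@@H]2COC(C)(C)O2 | intermediate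
41 | (5S,9S,10S) C7 ketone with the tert-butyl isobutyrate unit on C5, vinyl-half series (C8 epimers) | CC1C(=O)C[C@H](C(C)(C)C(=O)OC(C)(C)C)[C@@](C)(CC(=O)OC(C)(C)C)[C@H]1CC[C@@](C)(O[Si](CC)(CC)CC)[C@@H]2COC(C)(C)O2 | intermediate
42 | (5S,9R,10S) C7=C8 enol triflate, vinyl-half series | CC1=C(OS(=O)(=O)C(F)(F)F)C[C@H](C(C)(C)C(=O)OC(C)(C)C)[C@@](C)(CC(=O)OC(C)(C)C)[C@H]1CC[C@@](C)(O[Si](CC)(CC)CC)[C@@H]2COC(C)(C)O2 | intermediate
43 | (5S,9S,10S) C7=C8 alkene, vinyl-half series | CC1=CC[C@H](C(C)(C)C(=O)OC(C)(C)C)[C@@](C)(CC(=O)OC(C)(C)C)[C@H]1CC[C@@](C)(O[Si](CC)(CC)CC)[C@@H]2COC(C)(C)O2 | intermediate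
44 | (5S,8S,9R,10R,13R,14S) diol diacid, vinyl-half series | OC[C@H](O)[C@@]1(C)CC[C@@H]2[C@](C)(CC(=O)O)[C@@H](C(C)(C)C(=O)O)CC[C@]2(C)O1 | intermediate
45 | diallyl ester of 44 | OC[C@H](O)[C@@]1(C)CC[C@@H]2[C@](C)(CC(=O)OCC=C)[C@@H](C(C)(C)C(=O)OCC=C)CC[C@]2(C)O1 | intermediate
46 | cyclic 14,15-thiocarbonate of 45 | S=C1OC[C@H](O1)[C@@]2(C)CC[C@@H]3[C@](C)(CC(=O)OCC=C)[C@@H](C(C)(C)C(=O)OCC=C)CC[C@]3(C)O2 | intermediate
47 | (5S,8S,9R,10R,13R) vinyl diallyl ester | C=C[C@@]1(C)CC[C@@H]2[C@](C)(CC(=O)OCC=C)[C@@H](C(C)(C)C(=O)OCC=C)CC[C@]2(C)O1 | intermediate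
48 | C2 acid of the vinyl half (C3 allyl ester) | C=C[C@@]1(C)CC[C@@H]2[C@](C)(CC(=O)O)[C@@H](C(C)(C)C(=O)OCC=C)CC[C@]2(C)O1 | intermediate
49 | triallyl ester of the target | C=C[C@@]1(C)CC[C@@H]2[C@](C)(CC(=O)OC[C@@H](O)[C@]3(C)CC[C@@H]4[C@](C)(CC(=O)OCC=C)[C@@H](C(C)(C)C(=O)OCC=C)CC[C@]4(C)O3)[C@@H](C(C)(C)C(=O)OCC=C)CC[C@]2(C)O1 | intermediate
50 | CNP0271961.3 | C=C[C@@]1(C)CC[C@@H]2[C@](C)(CC(=O)OC[C@@H](O)[C@]3(C)CC[C@@H]4[C@](C)(CC(=O)O)[C@@H](C(C)(C)C(=O)O)CC[C@]4(C)O3)[C@@H](C(C)(C)C(=O)O)CC[C@]2(C)O1 | target

## Step count and risk

Total step count: 39. Longest linear sequence: 21 steps (6 to 50 through the vinyl-half branch: steps 19 to 37, then 38 and 39). The diol-half branch contributes 16 steps (3 to 18) before the union.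

Steps least certain to work:

Step 11 (key step; step 27 shares the risk). Three things may go wrong.
- The very nucleophilic diene may add to the activated formyl carbon (Mukaiyama aldol or hetero-Diels–Alder pathway) instead of the C=C bond.
- The β-substituent may slow the cycloaddition until the acid-sensitive diene is consumed by protodesilylation.
- The sense or level of facial selectivity is not established for an enal of this substitution pattern with this diene. If the adduct proved to be the other ring diastereomer, the catalyst from (S)-α,α-diphenylprolinol would be used.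

Fallback, from 14 back to 17: 14 is heated without any acid with (E)-1-(dimethylamino)-3-(tert-butyldimethylsilyloxy)buta-1,3-diene in toluene. This diene is reactive enough for a thermal cycloaddition, and without a Lewis acid the formyl carbon is not activated. The product is the amino cycloadduct F1 as both ring-face diastereomers. Dilute acid then gives 17 together with its (9R,10S) ring diastereomer F2. The two are diastereomers because of the chain stereocentres, and are separated by chromatography; the route continues from 17.

Step 12 (and 28). Hydride transfer to the conjugated ketone, or condensation of the hydrazide at C7, may compete with the intended reduction of the hindered neopentylic aldehyde hydrazone.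

Fallback, from 17 back to 19: NaBH(OAc)3 reduces only the aldehyde to the neopentylic alcohol F3. I2, PPh3 and imidazole in warm toluene convert it into the primary iodide F4. Radical reduction with n-Bu3SnH and azobisisobutyronitrile gives 19.

Step 14 (and 30). Addition at C5 may fail or stall because the new bond joins a quaternary carbon to a carbon flanked by quaternary C10, and attack at the carbonyl carbon or on the acetonide may then take over. Facial selectivity could also erode if the half-chair with the axial C9 chain reacts.

Fallback, from 20 back to 22: the lithium enolate of 4 (LiN(i-Pr)2, THF, then DMPU) is added to 20 and the mixture is warmed from −78 to 0 °C. The 1,2-adduct reverts and the conjugate adduct accumulates under thermodynamic control; protonation gives 22 directly. No new compound is isolated.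

Step 15 (and 31). Loss of the C6 proton instead of the C8 proton would give the regioisomeric, less substituted triflate. The acetonide may also suffer from the triflating agent.

Fallback, from 22 back to 23: i-Pr2NMgBr in Et2O followed by Me3SiCl, Et3N and HMPA equilibrates the magnesium enolates and gives the tetrasubstituted C7=C8 trimethylsilyl enol ether F5, which is isolated. CsF and PhNTf2 in dimethoxyethane then convert F5 into 23 with the regiochemistry already fixed.

Step 17 (and 33). Several processes are asked of one acid treatment. The C8 cation may eliminate or be captured by a carboxyl group or by the freed C14 hydroxyl. Ring closure may also lag behind the deprotections, giving mixtures.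

Fallback, from 24 back to 25: Bu4NF in THF removes the triethylsilyl group to give the tertiary alcohol F6. Hg(OCOCF3)2 in CH2Cl2 followed by alkaline NaBH4 effects intramolecular alkoxymercuration and demercuration (anti addition, oxygen to the tertiary C8, the same cis-fused ring for conformational reasons) and gives the ring-closed di-tert-butyl ester acetonide F7. CF3CO2H/H2O then removes the tert-butyl and acetonide groups to give 25.

## Further compounds

F1 | step 11 | amino cycloadduct of 14 with (E)-1-(dimethylamino)-3-(tert-butyldimethylsilyloxy)buta-1,3-diene (both ring-face diastereomers, C11 cis to the acetic arm) | CN(C)C1C=C(O[Si](C)(C)C(C)(C)C)CC(CC[C@](C)(O[Si](CC)(CC)CC)[C@H]2COC(C)(C)O2)C1(C=O)CC(=O)OC(C)(C)C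
F2 | step 11 | (9R,10S) ring diastereomer of 17 | O=C1C=C[C@](C=O)(CC(=O)OC(C)(C)C)[C@H](CC[C@](C)(O[Si](CC)(CC)CC)[C@H]2COC(C)(C)O2)C1
F3 | step 12 | C20 alcohol from 17 (hydroxymethyl on C10) | OC[C@@]1(CC(=O)OC(C)(C)C)C=CC(=O)C[C@@H]1CC[C@](C)(O[Si](CC)(CC)CC)[C@H]2COC(C)(C)O2
F4 | step 12 | C20 iodide from F3 (iodomethyl on C10) | IC[C@@]1(CC(=O)OC(C)(C)C)C=CC(=O)C[C@@H]1CC[C@](C)(O[Si](CC)(CC)CC)[C@H]2COC(C)(C)O2
F0 | step 14 | none | none
F5 | step 15 | C7=C8 trimethylsilyl enol ether of 22 | CC1=C(O[Si](C)(C)C)C[C@H](C(C)(C)C(=O)OC(C)(C)C)[C@@](C)(CC(=O)OC(C)(C)C)[C@H]1CC[C@](C)(O[Si](CC)(CC)CC)[C@H]2COC(C)(C)O2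
F6 | step 17 | C13 tertiary alcohol from 24 | CC1=CC[C@H](C(C)(C)C(=O)OC(C)(C)C)[C@@](C)(CC(=O)OC(C)(C)C)[C@H]1CC[C@](C)(O)[C@H]2COC(C)(C)O2
F7 | step 17 | ring-closed di-tert-butyl ester acetonide of the diol half | CC1(C)OC[C@@H](O1)[C@]2(C)CC[C@@H]3[C@](C)(CC(=O)OC(C)(C)C)[C@@H](C(C)(C)C(=O)OC(C)(C)C)CC[C@]3(C)O2
A1 | alternative 1 | seven-membered 2,3-seco-anhydride of the vinyl half | C=C[C@@]1(C)CC[C@@H]2[C@]3(C)CC(=O)OC(=O)C(C)(C)[C@H]3CC[C@]2(C)O1
A2 | alternative 1 | ring A 2,3-diketone of the tricyclic vinyl half | C=C[C@@]1(C)CC[C@@H]2[C@]3(C)CC(=O)C(=O)C(C)(C)[C@H]3CC[C@]2(C)O1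
A3 | alternative 2 | cis-fused bicyclic δ-lactone aldehyde | O=C1CC[C@@H]2[C@](C)(CC=O)[C@@H](C(C)(C)C(=O)OC)CC[C@]2(C)O1
A4 | alternative 2 | acyclic Z-olefin enal tert-butyl ester | O=C/C=C(C)/[C@@H](C(C)(C)C(=O)OC)CC/C(C)=C\CCC(=O)OC(C)(C)C
A5 | alternative 3 | triallyl ester of the target (identical with 49) | C=C[C@@]1(C)CC[C@@H]2[C@](C)(CC(=O)OC[C@@H](O)[C@]3(C)CC[C@@H]4[C@](C)(CC(=O)OCC=C)[C@@H](C(C)(C)C(=O)OCC=C)CC[C@]4(C)O3)[C@@H](C(C)(C)C(=O)OCC=C)CC[C@]2(C)O1
A6 | alternative 3 | C10 diazoketone of the vinyl half (C3 allyl ester) | C=C[C@@]1(C)CC[C@@H]2[C@](C)(C(=O)C=[N+]=[N-])[C@@H](C(C)(C)C(=O)OCC=C)CC[C@]2(C)O1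
A7 | alternative 3 | ketene from A6 | C=C[C@@]1(C)CC[C@@H]2[C@](C)(C=C=O)[C@@H](C(C)(C)C(=O)OCC=C)CC[C@]2(C)O1
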